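Numbers refer to the compound list that follows the steps; ring and atom labels (rings A, B, C, D; O1, C2, C3, C4, C4a, C5 to C8, C8a) are those of the flavan skeleton of the target 21.

## Analysis of the target

Target 21 is a 4-arylflavan. A 3,4-dihydro-2H-chromene (aromatic ring A fused to the pyran ring C) carries a hydroxyl on C7 and a 4-hydroxyphenyl group (ring B) on C2. On C4 it carries a 2,4,6-trihydroxyphenyl ring (ring D) with an unbranched dodecanoyl chain on its 3-position.

There are two stereocentres, C2 (R) and C4 (S), 1,3-related across the C3 methylene. The two aryl groups lie trans on ring C, so no cis-selective hydrogenation or equilibration can be counted on, and each centre needs its own control element.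

The sensitive sites are the five phenols and the acylphloroglucinol (oxidation, C-alkylation). C4 is benzylic to two electron-rich rings, with O7 para to C4a, so acid can cleave or epimerise the C4–ring D bond. The C2–O1 bond is a p-oxygenated benzylic ether that can ionise.

The main difficulty is regiochemical and stereochemical at C4. Joining C4 to a resorcinol-type ring A or to a phloroglucinol ring D by electrophilic substitution meets several nucleophilic positions and passes through a planar cation.

The strategy rests on the oxygen pattern of ring A. The oxygens on C7 and C8a are 1,3-related and C4a is para to C7, which is the pattern of a 4-substituted cyclohexane-1,3-dione. C4a can therefore be a former malonate carbon, C8a a former ester carbon, and C5 to C8 the four carbons of methyl vinyl ketone. Ring C then closes by condensation of the C2 hydroxyl with the C8a carbonyl, a bond at neither stereocentre.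

## Retrosynthetic reasoning

**21 to 20.** The four aryl benzyl ethers are cut first. Benzyl ethers pass through alkoxide, hot halide, desilylation and an aerobic palladium step, and their hydrogenolysis is neutral. Acid, which would threaten the C4–ring D bond and the C2–O1 ether of 21, is avoided at the end. The O7 hydroxyl needs no protection because it only comes into being in the preceding step.

**20 to 18 (through 19).** Ring A is taken back by one oxidation level to the 3-oxycyclohexenone 18. Forward, hydrogens are removed from C5 and C6 to give dienone 19, whose C4a hydrogen moves to O7 on aromatisation. The gain is that ring A need not be introduced as a resorcinol. Its carbons are assembled by carbonyl chemistry around a C4–C4a bond that already exists, so there is no choice among resorcinol positions and C4 is never a cation.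

**18 to 16 (through 17).** The O1–C8a bond of the vinylogous ester is cut, giving a C2 carbinol and a 4-substituted cyclohexane-1,3-dione. The cut is made here because the bond lies at neither stereocentre, so C2 and C4 can be set earlier in an open chain and merely carried. Of the two dione carbonyls only C8a can be reached through a six-membered ring. The forward reaction is desilylation and dehydrative condensation, and it must stay mild enough not to ionise the benzylic C2–O bond.

**16 to 15.** A methoxycarbonyl group is put back on C4a. It is the second activating group of the malonate that makes the annulation possible. Forward it is removed by halide-mediated dealkoxycarbonylation, which attacks the methyl group and is therefore indifferent to the crowding around the quaternary carbon. It must go before the silyl ether does, because a free C2 hydroxyl would lactonise onto this ester.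

**15 to 12 and 13 (through 14).** This is the key disconnection. C8–C8a is cut (retro-Claisen) and then C4a–C5 (retro-Michael). Methyl vinyl ketone 13 supplies C5, C6, C7 and C8, and the substituted malonate 12 supplies C4a and C8a. One operation closes the carbocycle of ring A with the correct 1,3-dioxygenation and with C4 already bonded to C4a. The forward step needs only chemoselectivity.

**12 to 11 to 10.** The silyl ether is removed and the C2–H bond is cut back to the aryl ketone. The ketone is reduced before the annulation for two reasons. A carbonyl at C2 would allow the malonate to leave C4 by retro-Michael reaction under base. A reagent-controlled reduction is also simplest on the open chain. A tri(propan-2-yl)silyl ether is preferred to a smaller silyl group because it must survive chloride in wet DMSO above 100 °C. It also keeps the C2 oxygen from lactonising onto the esters during the base steps.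

**10 to 8 and 9.** The C4–C4a bond is cut between the β-carbon of chalcone 8 and dimethyl malonate 9. This polarity is chosen because catalytic asymmetric additions of malonates to chalcones are well established, whereas aryl methyl ketones are poor enamine donors toward a crowded β-aryl acceptor. The forward reaction sets C4.

**8 to 6 and 7.** The C3=C4 double bond is cut by retro-aldol condensation into the non-enolisable aldehyde 6 and 4'-benzyloxyacetophenone 7, which brings in ring B, C2 and C3.

**6 to 5 to 3 to 1 and 2.** The benzyl ethers, the formyl group and the acyl group of ring D are removed in turn. Phloroglucinol 1 is symmetric, so acylation with 2 has no regiochemistry, and the two free positions of 3 are equivalent, so formylation fixes the 1,3-relationship of acyl chain and C4 automatically. The acyl group is installed first rather than last. A late acylation would have to distinguish ring D from ring A and would expose the acid-labile 4-arylflavan to Lewis acid.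

## Alternatives that were turned down

**Alternative 1:** Ring D is disconnected instead, across C1'–C6', C2'–C3' and C5'–C6'. Forward, the 4-(silyloxyethynyl)chroman A1 is heated with 3-(benzyloxy)cyclobut-2-en-1-one A2. The vinylketene from A2 adds to the ynol ether, and ring opening followed by six-electron electrocyclisation gives phenol A3.
- For it: three carbon–carbon bonds and ring D form in one neutral, reagent-free step. The regiochemistry follows from the polarity of the ynol ether. The three oxygens of ring D emerge differentiated (free, silyl, benzyl), which the chosen route does not offer.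
- Against it: A3 still lacks the dodecanoyl group. It would have to be introduced with 2 under Friedel–Crafts or Fries conditions on an acid-sensitive 4-arylflavan whose ring A competes. A1 presupposes the complete chroman with both stereocentres, so the C4–ring A problem is postponed rather than solved. The C4 hydrogen of A1 is both benzylic and propargylic, so the strongly basic chemistry needed to make an ynol ether invites epimerisation or allene formation.
- Comparison: alternative 1 is stronger in the construction of ring D itself. The chosen strategy brings ring D in fully substituted from 1 and 2 in three steps and spends its key step on ring A, where the regiochemical problem lies.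

**Alternative 2:** Ring B is disconnected across C1''–C6'' and C2''–C3''. Forward, the C2 acetaldehyde A4 and methyl vinyl ketone 13 undergo amine-catalysed Michael addition and aldol condensation to the cyclohexenone A5, which is then dehydrogenated to the phenol.
- For it: the reaction type is as well known as the one chosen, runs under mild organocatalytic conditions, needs the same single dehydrogenation, and ring B has no regiochemistry to get wrong. On mildness of the annulation it is at least equal.
- Against it: in A4 the ring oxygen O1 sits β to the aldehyde carbonyl, so enamine or enolate formation opens ring C by E1cB loss of the ring A phenoxide, and re-closure scrambles C2. The same vinylogous elimination threatens A5 during dehydrogenation. The annulation also builds the one ring that is available for nothing as 7, while the whole 4-arylchroman, with C4 attached to ring A and both stereocentres, must already be in place.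
- Comparison: the chosen strategy applies the same annulation logic where it removes a real problem, and carries no acidic position β to O1 at any stage.

**Alternative 3:** Ring C is disconnected across O1–C2 and C4–C4a. Forward, anodic oxidation of the trans-diarylcyclopropane A6 in the presence of 3-(benzyloxy)phenol A7 gives an arene radical cation. The phenol oxygen attacks C2 with inversion, the C4 radical is oxidised to the cation, and this is captured by the position para to the benzyloxy group to give the bromo flavan A8. The acyl chain follows by halogen–metal exchange and acylation with 2.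
- For it: it is the most convergent of the four and clearly shorter, and C2 is set stereospecifically from an accessible enantiopure cyclopropane.
- Against it: C4 passes through a planar benzylic cation, so its configuration depends only on the diastereoselectivity of the ring closure. A7 and the benzyl aryl ethers are oxidised at potentials close to or below that of A6, so the site of electron transfer is not secured. The phenol is ambident toward the radical cation. The use of one phenol as oxygen and then carbon nucleophile on a diarylcyclopropane has no close precedent.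
- Comparison: alternative 3 wins on step economy. The chosen strategy is longer, but every step has direct precedent, C4 is set by catalyst control, and C4 never becomes a cation.

Key step: step 8

Assumption: the quinine-series thiourea catalyst of step 5 is taken to deliver the malonate to the face that gives (S) at C4, by analogy with its additions to simple chalcones; the quinidine-derived pseudoenantiomer would serve the other face, and the sense would be confirmed on the first batch.

## Route

**Step 1**
Reactants: 1 phloroglucinol; 2 dodecanoyl (lauroyl) chloride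
Product: 3 1-(2,4,6-trihydroxyphenyl)dodecan-1-one
Conditions: AlCl3 (3 equiv), CH2Cl2/PhNO2, 0 → 40 °C; aq. HCl
Reagents that add atoms: none
Why: Friedel–Crafts C-acylation of the symmetric, very electron-rich arene, so there is no regiochemistry; the chelated aryl ketone deactivates the ring and should stop the reaction at monoacylation.

**Step 2**
Reactants: 3 1-(2,4,6-trihydroxyphenyl)dodecan-1-one
Product: 5 3-dodecanoyl-2,4,6-trihydroxybenzaldehyde, via iminium chloride 4 (not isolated)
Conditions: POCl3 (1.2 equiv), DMF (1.5 equiv), EtOAc, 0 °C → rt; then H2O, 50 °C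
Reagents that add atoms: N,N-dimethylformamide CN(C)C=O; water O
Why: Vilsmeier–Haack formylation; the two free ring positions of 3 are equivalent, and the first iminium group deactivates the ring against a second attack. Low temperature and near-stoichiometric reagent should favour ring C-formylation of the phloroglucinol nucleus over reaction at the ketone methylene.

**Step 3**
Reactants: 5 3-dodecanoyl-2,4,6-trihydroxybenzaldehyde
Product: 6 2,4,6-tris(benzyloxy)-3-dodecanoylbenzaldehyde
Conditions: BnBr (4 equiv), K2CO3 (5 equiv), Bu4NI (cat.), DMF, 60 °C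
Reagents that add atoms: benzyl bromide BrCc1ccccc1
Why: Williamson etherification; a dipolar aprotic solvent favours O- over C-alkylation, and the one remaining ring CH is deactivated by two carbonyl groups. The chelated hydroxyls need the excess reagent and warming.

**Step 4**
Reactants: 6 2,4,6-tris(benzyloxy)-3-dodecanoylbenzaldehyde; 7 1-[4-(benzyloxy)phenyl]ethan-1-one
Product: 8 (2E)-1-[4-(benzyloxy)phenyl]-3-[2,4,6-tris(benzyloxy)-3-dodecanoylphenyl]prop-2-en-1-one
Conditions: 7 (1.3 equiv), KOH, EtOH/THF, rt
Reagents that add atoms: none
Why: Claisen–Schmidt aldol condensation between a non-enolisable aldehyde and a methyl ketone, with E1cB dehydration giving the E-enone. The methylene enolate of the dodecanoyl ketone, shielded by two ortho ethers, is the slower donor and could not reach the aldehyde of its own ring.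

**Step 5**
Reactants: 8 (2E)-chalcone; 9 dimethyl malonate
Product: 10 dimethyl 2-[(1S)-3-[4-(benzyloxy)phenyl]-3-oxo-1-[2,4,6-tris(benzyloxy)-3-dodecanoylphenyl]propyl]propanedioate
Conditions: 9 (3 equiv), 9-amino-9-deoxy-epi-quinine 3,5-bis(trifluoromethyl)phenyl thiourea (10 mol%), PhMe (1 M), rt → 40 °C
Reagents that add atoms: none
Why: Bifunctional thiourea–tertiary amine catalysed asymmetric Michael addition of a malonate to a chalcone. The thiourea binds the enone carbonyl while the quinuclidine deprotonates the malonate and delivers it to one face of the β-carbon, which sets C4 as S. The two ortho ethers twist ring D out of conjugation and the acyl group withdraws electrons, so the β-carbon should remain electrophilic enough.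

**Step 6**
Reactants: 10 the (1S)-keto malonate
Product: 11 dimethyl 2-[(1S,3R)-3-[4-(benzyloxy)phenyl]-3-hydroxy-1-[2,4,6-tris(benzyloxy)-3-dodecanoylphenyl]propyl]propanedioate
Conditions: (S)-2-methyl-CBS-oxazaborolidine (0.2 equiv), BH3·SMe2 (0.7 equiv), THF, −20 °C; MeOH; cold neutral work-up
Reagents that add atoms: none
Why: Corey–Bakshi–Shibata reduction; the aryl group acts as the large substituent, so the (S)-catalyst should give the (R)-carbinol (C2) under reagent control regardless of the remote C4 centre. The dodecanoyl ketone, twisted between two ortho benzyloxy groups, should be spared, and the non-basic medium avoids retro-Michael loss of the malonate. The crude alcohol is silylated at once to forestall δ-lactonisation.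

**Step 7**
Reactants: 11 the (1S,3R)-hydroxy malonate
Product: 12 dimethyl 2-[(1S,3R)-3-[4-(benzyloxy)phenyl]-1-[2,4,6-tris(benzyloxy)-3-dodecanoylphenyl]-3-{[tri(propan-2-yl)silyl]oxy}propyl]propanedioate
Conditions: TIPSOTf (1.3 equiv), 2,6-lutidine (2 equiv), CH2Cl2, −78 → 0 °C
Reagents that add atoms: tri(propan-2-yl)silyl trifluoromethanesulfonate CC(C)[Si](OS(=O)(=O)C(F)(F)F)(C(C)C)C(C)C
Why: O-silylation of a secondary alcohol with a silyl triflate and a hindered pyridine base. It is fast at low temperature, so lactonisation cannot compete, and the weak base does not enolise the malonate or the ketone.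

**Step 8**
Reactants: 12 the silyl-protected malonate; 13 methyl vinyl ketone (but-3-en-2-one)
Product: 15 methyl 1-[(1R,3R)-3-[4-(benzyloxy)phenyl]-1-[2,4,6-tris(benzyloxy)-3-dodecanoylphenyl]-3-{[tri(propan-2-yl)silyl]oxy}propyl]-2,4-dioxocyclohexane-1-carboxylate as a mixture of epimers at ring C1, via Michael adduct 14 (not isolated)
Conditions: 13 (1.5 equiv), K2CO3 (0.3 equiv), MeOH/THF, 0 °C → rt; filter, strip excess 13; NaOMe (3 equiv), MeOH/THF, 60 °C; AcOH
Reagents that add atoms: none
Why: Carbonate ionises the malonate C–H, the only acid of that strength in 12, and the stabilised anion adds to the terminal carbon of 13 (Michael addition), forming C4a–C5 and giving 14. Methoxide then forms the methyl ketone enolate reversibly; it attacks one ester carbonyl and expels methoxide (Claisen condensation of the Dieckmann type), forming C8–C8a. The closest known reaction is the Michael–Claisen annulation of 2-alkylmalonates with methyl vinyl ketone to 4-alkoxycarbonylcyclohexane-1,3-diones. Ring A closes in a 6-(enolexo)-exo-trig mode, whereas the other enolate of that ketone (at C6) could only form a four-membered ring. Deprotonation of the product between the C7 and C8a carbonyls takes it out of the retro-Claisen equilibrium until the acetic acid quench. The new quaternary centre C4a forms from two diastereotopic esters as a mixture of epimers under no control and needs none, because it is destroyed on aromatisation; the descriptor at chain C1 changes from S to R only through the priority rules. C4 and C2 are untouched, since C4–H is not acidic and no carbonyl remains at C2 to permit retro-Michael cleavage of C4–C4a. The step needs only chemoselectivity: the dodecanoyl ketone can enolise under methoxide but finds no electrophile within reach of a five- or six-membered ring (attack on an ester would need an eight-membered one), excess 13 is removed before methoxide is added, and the silyl ether keeps the C2 oxygen from lactonising onto the esters.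

**Step 9**
Reactants: 15 the dioxocyclohexanecarboxylate
Product: 16 4-[(1S,3R)-3-[4-(benzyloxy)phenyl]-1-[2,4,6-tris(benzyloxy)-3-dodecanoylphenyl]-3-{[tri(propan-2-yl)silyl]oxy}propyl]cyclohexane-1,3-dione as a mixture of epimers at ring C4
Conditions: LiCl (5 equiv), H2O (3 equiv), DMSO, 120–130 °C
Reagents that add atoms: none
Why: Krapcho dealkoxycarbonylation; chloride attacks the ester methyl group, so the crowded quaternary carbon is no obstacle, and the resulting β-keto carboxylate loses CO2. The bulky tri(propan-2-yl)silyl ether and the benzyl ethers should withstand chloride in hot wet DMSO.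

**Step 10**
Reactants: 16 the silyl-protected 4-substituted cyclohexane-1,3-dione
Product: 18 (2R,4S)-2-[4-(benzyloxy)phenyl]-4-[2,4,6-tris(benzyloxy)-3-dodecanoylphenyl]-2,3,4,4a,5,6-hexahydro-7H-chromen-7-one as a mixture of C4a epimers, via hydroxy dione 17 (not isolated)
Conditions: Bu4NF (3 equiv), THF, 0 °C → rt; AcOH; then PPTS (10 mol%), 4 Å MS, PhMe, 50 °C
Reagents that add atoms: none
Why: Fluoride desilylation, then intramolecular hemiketalisation and dehydration of the C2 hydroxyl onto the C8a carbonyl to the vinylogous ester; only C8a can be reached through a six-membered ring. The O1–C8a bond forms at neither stereocentre, so C2 (R) and C4 (S) are carried over unchanged. The acid is kept as weak as the dione itself so that the p-benzyloxybenzylic C2–O bond does not ionise.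

**Step 11**
Reactants: 18 the hexahydrochromen-7-one
Product: 20 1-{2,4,6-tris(benzyloxy)-3-[(2R,4S)-2-[4-(benzyloxy)phenyl]-7-hydroxy-3,4-dihydro-2H-chromen-4-yl]phenyl}dodecan-1-one, via dienone 19 (not isolated)
Conditions: Pd(OCOCF3)2 (10 mol%), 2-(dimethylamino)pyridine (20 mol%), TsOH·H2O (10 mol%), O2 (1 atm), DMSO, 80 °C
Reagents that add atoms: none
Why: Aerobic dehydrogenation of a cyclohexenone to a phenol catalysed by divalent palladium: palladation at C6, β-hydride elimination from C5, tautomerisation of dienone 19 with loss of the C4a stereocentre, and reoxidation of zerovalent palladium by O2. The sulfonic acid is kept below the aminopyridine loading so that the medium stays buffered while O1–C2 is still a benzylic vinylogous ester. Any dehydrogenation of the dodecanoyl chain would be undone by the hydrogen of step 12.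

**Step 12**
Reactants: 20 the tetrabenzyl ether phenol
Product: 21 1-{2,4,6-trihydroxy-3-[(2R,4S)-7-hydroxy-2-(4-hydroxyphenyl)-3,4-dihydro-2H-chromen-4-yl]phenyl}dodecan-1-one (the target)
Conditions: H2 (1 atm), 10% Pd/C, EtOAc/MeOH, rt
Reagents that add atoms: none
Why: Hydrogenolysis of four aryl benzyl ethers under neutral conditions. The hydrogen-bonded acylphloroglucinol ketone and the cyclic C2–O1 ether react much more slowly than O-benzyl groups at 1 atm and room temperature, and the reaction would be stopped at full debenzylation.

## Compound list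

1 | phloroglucinol (benzene-1,3,5-triol) | Oc1cc(O)cc(O)c1 | starting material
2 | dodecanoyl (lauroyl) chloride | CCCCCCCCCCCC(Cl)=O | starting material
3 | 1-(2,4,6-trihydroxyphenyl)dodecan-1-one | CCCCCCCCCCCC(=O)c1c(O)cc(O)cc1O | intermediate
4 | N-[(3-dodecanoyl-2,4,6-trihydroxyphenyl)methylidene]-N-methylmethanaminium chloride | CCCCCCCCCCCC(=O)c1c(O)cc(O)c(C=[N+](C)C)c1O.[Cl-] | intermediate (not isolated)
5 | 3-dodecanoyl-2,4,6-trihydroxybenzaldehyde | CCCCCCCCCCCC(=O)c1c(O)cc(O)c(C=O)c1O | intermediate
6 | 2,4,6-tris(benzyloxy)-3-dodecanoylbenzaldehyde | CCCCCCCCCCCC(=O)c1c(OCc2ccccc2)cc(OCc2ccccc2)c(C=O)c1OCc1ccccc1 | intermediate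
7 | 1-[4-(benzyloxy)phenyl]ethan-1-one (4'-benzyloxyacetophenone) | CC(=O)c1ccc(OCc2ccccc2)cc1 | starting material
8 | (2E)-1-[4-(benzyloxy)phenyl]-3-[2,4,6-tris(benzyloxy)-3-dodecanoylphenyl]prop-2-en-1-one | CCCCCCCCCCCC(=O)c1c(OCc2ccccc2)cc(OCc2ccccc2)c(/C=C/C(=O)c2ccc(OCc3ccccc3)cc2)c1OCc1ccccc1 | intermediate
9 | dimethyl malonate (dimethyl propanedioate) | COC(=O)CC(=O)OC | starting material
10 | dimethyl 2-[(1S)-3-[4-(benzyloxy)phenyl]-3-oxo-1-[2,4,6-tris(benzyloxy)-3-dodecanoylphenyl]propyl]propanedioate | CCCCCCCCCCCC(=O)c1c(OCc2ccccc2)cc(OCc2ccccc2)c([C@@H](CC(=O)c2ccc(OCc3ccccc3)cc2)C(C(=O)OC)C(=O)OC)c1OCc1ccccc1 | intermediate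
11 | dimethyl 2-[(1S,3R)-3-[4-(benzyloxy)phenyl]-3-hydroxy-1-[2,4,6-tris(benzyloxy)-3-dodecanoylphenyl]propyl]propanedioate | CCCCCCCCCCCC(=O)c1c(OCc2ccccc2)cc(OCc2ccccc2)c([C@@H](C[C@H](c2ccc(OCc3ccccc3)cc2)O)C(C(=O)OC)C(=O)OC)c1OCc1ccccc1 | intermediate
12 | dimethyl 2-[(1S,3R)-3-[4-(benzyloxy)phenyl]-1-[2,4,6-tris(benzyloxy)-3-dodecanoylphenyl]-3-{[tri(propan-2-yl)silyl]oxy}propyl]propanedioate | CCCCCCCCCCCC(=O)c1c(OCc2ccccc2)cc(OCc2ccccc2)c([C@@H](C[C@H](c2ccc(OCc3ccccc3)cc2)O[Si](C(C)C)(C(C)C)C(C)C)C(C(=O)OC)C(=O)OC)c1OCc1ccccc1 | intermediate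
13 | methyl vinyl ketone (but-3-en-2-one) | CC(=O)C=C | starting material
14 | dimethyl 2-[(1R,3R)-3-[4-(benzyloxy)phenyl]-1-[2,4,6-tris(benzyloxy)-3-dodecanoylphenyl]-3-{[tri(propan-2-yl)silyl]oxy}propyl]-2-(3-oxobutyl)propanedioate (same spatial arrangement as 12) | CCCCCCCCCCCC(=O)c1c(OCc2ccccc2)cc(OCc2ccccc2)c([C@@H](C[C@H](c2ccc(OCc3ccccc3)cc2)O[Si](C(C)C)(C(C)C)C(C)C)C(CCC(C)=O)(C(=O)OC)C(=O)OC)c1OCc1ccccc1 | intermediate (not isolated)
15 | methyl 1-[(1R,3R)-3-[4-(benzyloxy)phenyl]-1-[2,4,6-tris(benzyloxy)-3-dodecanoylphenyl]-3-{[tri(propan-2-yl)silyl]oxy}propyl]-2,4-dioxocyclohexane-1-carboxylate (both epimers at ring C1) | CCCCCCCCCCCC(=O)c1c(OCc2ccccc2)cc(OCc2ccccc2)c([C@@H](C[C@H](c2ccc(OCc3ccccc3)cc2)O[Si](C(C)C)(C(C)C)C(C)C)C2(C(=O)OC)CCC(=O)CC2=O)c1OCc1ccccc1 | intermediate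
16 | 4-[(1S,3R)-3-[4-(benzyloxy)phenyl]-1-[2,4,6-tris(benzyloxy)-3-dodecanoylphenyl]-3-{[tri(propan-2-yl)silyl]oxy}propyl]cyclohexane-1,3-dione (both epimers at ring C4) | CCCCCCCCCCCC(=O)c1c(OCc2ccccc2)cc(OCc2ccccc2)c([C@@H](C[C@H](c2ccc(OCc3ccccc3)cc2)O[Si](C(C)C)(C(C)C)C(C)C)C2CCC(=O)CC2=O)c1OCc1ccccc1 | intermediate
17 | 4-[(1S,3R)-3-[4-(benzyloxy)phenyl]-3-hydroxy-1-[2,4,6-tris(benzyloxy)-3-dodecanoylphenyl]propyl]cyclohexane-1,3-dione (both epimers at ring C4) | CCCCCCCCCCCC(=O)c1c(OCc2ccccc2)cc(OCc2ccccc2)c([C@@H](C[C@H](c2ccc(OCc3ccccc3)cc2)O)C2CCC(=O)CC2=O)c1OCc1ccccc1 | intermediate (not isolated)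
18 | (2R,4S)-2-[4-(benzyloxy)phenyl]-4-[2,4,6-tris(benzyloxy)-3-dodecanoylphenyl]-2,3,4,4a,5,6-hexahydro-7H-chromen-7-one (both C4a epimers) | CCCCCCCCCCCC(=O)c1c(OCc2ccccc2)cc(OCc2ccccc2)c([C@H]2C[C@H](c3ccc(OCc4ccccc4)cc3)OC3=CC(=O)CCC32)c1OCc1ccccc1 | intermediate
19 | (2R,4S)-2-[4-(benzyloxy)phenyl]-4-[2,4,6-tris(benzyloxy)-3-dodecanoylphenyl]-2,3,4,4a-tetrahydro-7H-chromen-7-one (both C4a epimers) | CCCCCCCCCCCC(=O)c1c(OCc2ccccc2)cc(OCc2ccccc2)c([C@H]2C[C@H](c3ccc(OCc4ccccc4)cc3)OC3=CC(=O)C=CC32)c1OCc1ccccc1 | intermediate (not isolated)
20 | 1-{2,4,6-tris(benzyloxy)-3-[(2R,4S)-2-[4-(benzyloxy)phenyl]-7-hydroxy-3,4-dihydro-2H-chromen-4-yl]phenyl}dodecan-1-one | CCCCCCCCCCCC(=O)c1c(OCc2ccccc2)cc(OCc2ccccc2)c([C@H]2C[C@H](c3ccc(OCc4ccccc4)cc3)Oc3cc(O)ccc32)c1OCc1ccccc1 | intermediate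
21 | 1-{2,4,6-trihydroxy-3-[(2R,4S)-7-hydroxy-2-(4-hydroxyphenyl)-3,4-dihydro-2H-chromen-4-yl]phenyl}dodecan-1-one | CCCCCCCCCCCC(=O)c1c(O)cc(O)c([C@H]2C[C@H](c3ccc(O)cc3)Oc3cc(O)ccc32)c1O | target

## Step count and least certain steps

Total step count: 12. Longest linear sequence: 12 steps (1 to 21); compounds 2, 7, 9 and 13 enter as purchased reagents.

**Step 8 (key step).** The most likely failure is slow or incomplete conjugate addition, because the malonate carbon sits next to a tertiary centre that carries a doubly ortho-substituted aryl ring. The second risk is reversal of that addition once methoxide is present, since loss of 13 relieves the crowded quaternary carbon before the Claisen closure has trapped it. Polymerisation of 13 under base is a further drain.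
Fallback, setting out from 12 and returning at 14: the anion of 12 (Cs2CO3 cat., THF, 0 °C) is added to but-3-yn-2-one. This acceptor is slimmer and far more electrophilic, and its adduct cannot revert because the vinyl anion is protonated at once. It should give the (E)-enone malonate F1. Conjugate reduction of F1 with [(Ph3P)CuH]6 (cat.) and PhSiH3 in toluene, which leaves hindered ketones and benzyl ethers alone, would deliver 14 after work-up. Compound 14 is then closed to 15 by the alkoxide treatment of step 8.

**Step 11.** Palladation of the electron-rich vinylogous ester at C6 may be sluggish, so that catalyst decomposition to palladium black overtakes turnover. Prolonged heating with the acid co-catalyst could ionise the C2–O1 bond, which at this stage is a benzylic vinylogous ester, with loss of configuration at C2.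
Fallback, setting out from 18 and returning at 21: 18 is treated with LiN(SiMe3)2 (2.4 equiv, THF, −78 °C), which enolises both C6 of the vinylogous ester and the methylene of the dodecanoyl ketone, and then with PhSeBr to give the bis(phenylselanyl) compound F2. H2O2/pyridine (CH2Cl2, 0 °C) effects selenoxide syn-elimination at both sites. The ring gives dienone 19 and hence the phenol, and the chain gives an (E)-enone, that is the dodec-2-enoyl phenol F3. Hydrogenation under the conditions of step 12 saturates the chain alkene while it cleaves the benzyl ethers, so F3 goes directly to 21 with no acid or heat.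

**Step 5.** The β-carbon of 8 is flanked by two ortho benzyloxy groups, so conversion may stall. The same crowding may also disturb the catalyst–substrate arrangement, giving poor or even inverted facial selectivity.
Fallback, setting out from 8 and 9 and returning at 11: the addition is run without asymmetric induction (NaOMe cat., MeOH/THF, 0 °C) to give the racemic keto malonate F4. Reduction of F4 under the conditions of step 6 is controlled by the oxazaborolidine at the carbinol carbon for both enantiomers, so it should give 11 together with its (1R,3R)-diastereomer F5, each as a single enantiomer. The two are separated by chromatography and 11 is carried on, at the cost of half the material.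

**Step 10.** The acid-promoted dehydration may be accompanied by ionisation at the p-benzyloxybenzylic C2, giving epimerisation or elimination to a styrene. Alternatively the hemiketal may resist dehydration under acid this mild.
Fallback, setting out from 10 and returning at 18: ring C is closed by displacement at C2 with inversion instead of condensation at C8a. Ketone 10 is reduced with (R)-2-methyl-CBS-oxazaborolidine/BH3·SMe2 to the (1S,3S)-hydroxy malonate F6, which is silylated as in step 7 to the (1S,3S)-silyl ether F7. The conditions of steps 8 and 9 then take F7 through the Michael adduct F8 (not isolated) and the dioxocyclohexanecarboxylate F9 to the dione F10. Bu4NF gives the (1S,3S)-hydroxy dione F11. With PPh3/DIAD (THF, 0 °C) the acidic enol oxygen on C8a should displace the activated C2 oxygen intramolecularly with inversion (Mitsunobu etherification), giving 18 under neutral conditions.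

## Further compounds

F1 | step 8 | dimethyl 2-[(1R,3R)-3-[4-(benzyloxy)phenyl]-1-[2,4,6-tris(benzyloxy)-3-dodecanoylphenyl]-3-{[tri(propan-2-yl)silyl]oxy}propyl]-2-[(1E)-3-oxobut-1-en-1-yl]propanedioate | CCCCCCCCCCCC(=O)c1c(OCc2ccccc2)cc(OCc2ccccc2)c([C@@H](C[C@H](c2ccc(OCc3ccccc3)cc2)O[Si](C(C)C)(C(C)C)C(C)C)C(/C=C/C(C)=O)(C(=O)OC)C(=O)OC)c1OCc1ccccc1
F2 | step 11 | (2R,4S)-2-[4-(benzyloxy)phenyl]-6-(phenylselanyl)-4-{2,4,6-tris(benzyloxy)-3-[2-(phenylselanyl)dodecanoyl]phenyl}-2,3,4,4a,5,6-hexahydro-7H-chromen-7-one (mixture at C4a, C6 and the chain carbon) | CCCCCCCCCCC([Se]c2ccccc2)C(=O)c1c(OCc2ccccc2)cc(OCc2ccccc2)c([C@H]2C[C@H](c3ccc(OCc4ccccc4)cc3)OC3=CC(=O)C([Se]c4ccccc4)CC32)c1OCc1ccccc1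
F3 | step 11 | (2E)-1-{2,4,6-tris(benzyloxy)-3-[(2R,4S)-2-[4-(benzyloxy)phenyl]-7-hydroxy-3,4-dihydro-2H-chromen-4-yl]phenyl}dodec-2-en-1-one | CCCCCCCCC/C=C/C(=O)c1c(OCc2ccccc2)cc(OCc2ccccc2)c([C@H]2C[C@H](c3ccc(OCc4ccccc4)cc3)Oc3cc(O)ccc32)c1OCc1ccccc1
F4 | step 5 | racemic dimethyl 2-{3-[4-(benzyloxy)phenyl]-3-oxo-1-[2,4,6-tris(benzyloxy)-3-dodecanoylphenyl]propyl}propanedioate | CCCCCCCCCCCC(=O)c1c(OCc2ccccc2)cc(OCc2ccccc2)c(C(CC(=O)c2ccc(OCc3ccccc3)cc2)C(C(=O)OC)C(=O)OC)c1OCc1ccccc1
F5 | step 5 | dimethyl 2-[(1R,3R)-3-[4-(benzyloxy)phenyl]-3-hydroxy-1-[2,4,6-tris(benzyloxy)-3-dodecanoylphenyl]propyl]propanedioate | CCCCCCCCCCCC(=O)c1c(OCc2ccccc2)cc(OCc2ccccc2)c([C@H](C[C@H](c2ccc(OCc3ccccc3)cc2)O)C(C(=O)OC)C(=O)OC)c1OCc1ccccc1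
F6 | step 10 | dimethyl 2-[(1S,3S)-3-[4-(benzyloxy)phenyl]-3-hydroxy-1-[2,4,6-tris(benzyloxy)-3-dodecanoylphenyl]propyl]propanedioate | CCCCCCCCCCCC(=O)c1c(OCc2ccccc2)cc(OCc2ccccc2)c([C@@H](C[C@@H](c2ccc(OCc3ccccc3)cc2)O)C(C(=O)OC)C(=O)OC)c1OCc1ccccc1
F7 | step 10 | dimethyl 2-[(1S,3S)-3-[4-(benzyloxy)phenyl]-1-[2,4,6-tris(benzyloxy)-3-dodecanoylphenyl]-3-{[tri(propan-2-yl)silyl]oxy}propyl]propanedioate | CCCCCCCCCCCC(=O)c1c(OCc2ccccc2)cc(OCc2ccccc2)c([C@@H](C[C@@H](c2ccc(OCc3ccccc3)cc2)O[Si](C(C)C)(C(C)C)C(C)C)C(C(=O)OC)C(=O)OC)c1OCc1ccccc1
F8 | step 10 | dimethyl 2-[(1R,3S)-3-[4-(benzyloxy)phenyl]-1-[2,4,6-tris(benzyloxy)-3-dodecanoylphenyl]-3-{[tri(propan-2-yl)silyl]oxy}propyl]-2-(3-oxobutyl)propanedioate | CCCCCCCCCCCC(=O)c1c(OCc2ccccc2)cc(OCc2ccccc2)c([C@@H](C[C@@H](c2ccc(OCc3ccccc3)cc2)O[Si](C(C)C)(C(C)C)C(C)C)C(CCC(C)=O)(C(=O)OC)C(=O)OC)c1OCc1ccccc1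
F9 | step 10 | methyl 1-[(1R,3S)-3-[4-(benzyloxy)phenyl]-1-[2,4,6-tris(benzyloxy)-3-dodecanoylphenyl]-3-{[tri(propan-2-yl)silyl]oxy}propyl]-2,4-dioxocyclohexane-1-carboxylate (both epimers at ring C1) | CCCCCCCCCCCC(=O)c1c(OCc2ccccc2)cc(OCc2ccccc2)c([C@@H](C[C@@H](c2ccc(OCc3ccccc3)cc2)O[Si](C(C)C)(C(C)C)C(C)C)C2(C(=O)OC)CCC(=O)CC2=O)c1OCc1ccccc1
F10 | step 10 | 4-[(1S,3S)-3-[4-(benzyloxy)phenyl]-1-[2,4,6-tris(benzyloxy)-3-dodecanoylphenyl]-3-{[tri(propan-2-yl)silyl]oxy}propyl]cyclohexane-1,3-dione (both epimers at ring C4) | CCCCCCCCCCCC(=O)c1c(OCc2ccccc2)cc(OCc2ccccc2)c([C@@H](C[C@@H](c2ccc(OCc3ccccc3)cc2)O[Si](C(C)C)(C(C)C)C(C)C)C2CCC(=O)CC2=O)c1OCc1ccccc1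
F11 | step 10 | 4-[(1S,3S)-3-[4-(benzyloxy)phenyl]-3-hydroxy-1-[2,4,6-tris(benzyloxy)-3-dodecanoylphenyl]propyl]cyclohexane-1,3-dione (both epimers at ring C4) | CCCCCCCCCCCC(=O)c1c(OCc2ccccc2)cc(OCc2ccccc2)c([C@@H](C[C@@H](c2ccc(OCc3ccccc3)cc2)O)C2CCC(=O)CC2=O)c1OCc1ccccc1
A1 | alternative 1 | (2R,4R)-7-(benzyloxy)-2-[4-(benzyloxy)phenyl]-4-({[tri(propan-2-yl)silyl]oxy}ethynyl)-3,4-dihydro-2H-chromene (same spatial arrangement as the target; the C4 descriptor changes through the priority rules) | CC(C)[Si](OC#C[C@H]1C[C@H](c2ccc(OCc3ccccc3)cc2)Oc2cc(OCc3ccccc3)ccc21)(C(C)C)C(C)C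
A2 | alternative 1 | 3-(benzyloxy)cyclobut-2-en-1-one | O=C1CC(OCc2ccccc2)=C1
A3 | alternative 1 | 5-(benzyloxy)-2-[(2R,4S)-7-(benzyloxy)-2-[4-(benzyloxy)phenyl]-3,4-dihydro-2H-chromen-4-yl]-3-{[tri(propan-2-yl)silyl]oxy}phenol | Oc1cc(OCc2ccccc2)cc(O[Si](C(C)C)(C(C)C)C(C)C)c1[C@H]1C[C@H](c2ccc(OCc3ccccc3)cc2)Oc2cc(OCc3ccccc3)ccc21
A4 | alternative 2 | 2-[(2R,4S)-7-(benzyloxy)-4-[2,4,6-tris(benzyloxy)-3-dodecanoylphenyl]-3,4-dihydro-2H-chromen-2-yl]acetaldehyde | CCCCCCCCCCCC(=O)c1c(OCc2ccccc2)cc(OCc2ccccc2)c([C@H]2C[C@H](CC=O)Oc3cc(OCc4ccccc4)ccc32)c1OCc1ccccc1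
A5 | alternative 2 | 4-[(2R,4S)-7-(benzyloxy)-4-[2,4,6-tris(benzyloxy)-3-dodecanoylphenyl]-3,4-dihydro-2H-chromen-2-yl]cyclohex-2-en-1-one (both epimers at the ring carbon) | CCCCCCCCCCCC(=O)c1c(OCc2ccccc2)cc(OCc2ccccc2)c([C@H]2C[C@H](C3C=CC(=O)CC3)Oc3cc(OCc4ccccc4)ccc32)c1OCc1ccccc1
A6 | alternative 3 | 1,3,5-tris(benzyloxy)-2-[(1R,2R)-2-[4-(benzyloxy)phenyl]cyclopropyl]-4-bromobenzene | Brc1c(OCc2ccccc2)cc(OCc2ccccc2)c([C@@H]2C[C@H]2c2ccc(OCc3ccccc3)cc2)c1OCc1ccccc1
A7 | alternative 3 | 3-(benzyloxy)phenol | Oc1cccc(OCc2ccccc2)c1
A8 | alternative 3 | (2R,4S)-7-(benzyloxy)-2-[4-(benzyloxy)phenyl]-4-[2,4,6-tris(benzyloxy)-3-bromophenyl]-3,4-dihydro-2H-chromene | Brc1c(OCc2ccccc2)cc(OCc2ccccc2)c([C@H]2C[C@H](c3ccc(OCc4ccccc4)cc3)Oc3cc(OCc4ccccc4)ccc32)c1OCc1ccccc1
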